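The numbers in the tables were computed with constants of no real substance; noise was put on by code.

I began with the fraction of L left, not the G made. I assumed that a fixed amount of working E takes the same fraction of L each minute, which is pseudo-first-order decay, so the logarithm of that fraction adds up as the minutes pass. I therefore defined Q as minus the natural logarithm of the fraction of L left, taken as one minus G, divided by the concentration of E charged. Runs with different charges of E should then share one curve of Q against time.

| flask | L | E | remark | time |
|---|---|---|---|---|
| elm | 0.050 M | 0.8 mol% | run made earlier |  |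
| ash | 0.050 M | 1.3 mol% | run made earlier |  |
| alder | 0.025 M | 0.57 mol% | run made earlier |  |
| flask | 0.050 M | 0.57 mol% |  | 5.0 min |

- elm (time / min: G / %, L / %): 0.333: 0.4, 98.1; 0.667: 2.0, 97.5; 1.50: 6.5, 92.3; 4.00: 11.3, 86.7
- ash (time / min: G / %, L / %): 1.00: 7.4, 93.4; 2.00: 12.5, 86.6; 3.00: 17.9, 84.5; 4.00: 17.6, 82.8
- alder (time / min: G / %, L / %): 1.00: 2.4, 99.3; 2.00: 3.1, 96.6; 3.00: 3.0, 95.8; 4.00: 5.0, 94.6

(readings scatter by 1 percentage point)

- the reaction counts as stopped when no species that holds the L changes by six tenths of a point or more over the second half of the time

- which holds at 5.0 min: what has brought the reaction to rest, or that it has not come to rest (forward and back rates have come level / it is still moving / no working catalyst is left / all of L has reacted)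
- the G standing at 5.0 min, as a percentage of the L charged

At 4.00 min, G gave Q = 298 L mol⁻¹ in the ash run and 300 L mol⁻¹ in the elm run. The alder run gave 360 L mol⁻¹, from a reading of 5.0 % with a scatter of 1 percentage point. So I accepted one curve.

In the ash run, Q reached 205 L mol⁻¹ at 2.00 min. The next equal stretch added 0.450 of that, and I read this as the share of working E surviving each stretch. Continuing the series gave my carried value, Q at the flask's 5.0 min, 323 L mol⁻¹. The flask charges 2.85 × 10⁻⁴ M of E, so I expected G = 8.79 %, with 2.3 points gained in the second half.

The forecast said it is still moving, with G at 7.3 %, lower than my figure. Its ground was plain: “The catalyst is therefore dying.”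

The flask gave it is still moving, with G at 10.5 %, and the forecast held on both counts.

    L + E → Z (k = 140 L mol⁻¹ min⁻¹)
    Z ⇌ E + G (K = 0.0620 M, k = 36.0 min⁻¹)
    E → J (k = 0.200 min⁻¹)

By its loss to J alone, E had a half-life of 3.5 min, shorter than the 17 min half-life of L by the making of Z alone, with the other concentrations held at their charge. At 5.00 min, the flask held 55.6 % of its catalyst as J and 89 % of its L. The flask's own G gives Q = 387 L mol⁻¹, higher than my 323 L mol⁻¹. The neighbour flask with 0.20 M of L reached G = 25.7 %, so its Q is 260 L mol⁻¹, lower than the flask's, and at 5.00 min it held 36.5 % of its catalyst as Z.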